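**Retrosynthetic overview**

1. Target 24 ⇐ C6-acetal 23 ⇐ (4+1) annulation of keto aldehyde 19 with a 1-bromovinyl chromium carbenoid from CH3CBr3: C15–C16, then C16–C13, closes ring D (C8, C14, C13, C16, C15) last.
2. Enabling feature: ring D is a 2-methylenecyclopentane-1,3-diol whose two carbinol carbons (C15, C13) both sit on the one sp2 carbon C16. It therefore unfolds to a 1,4-keto aldehyde (C15=O and C13=O joined through C8–C14) plus a vinylidene 1,1-dianion (C16=C17).
3. 19 ⇐ thioester 18 ⇐ 17: ring C by oxidative enolate coupling (C8–C14), which also sets quaternary C8. 17 ⇐ conjugate addition of a C11–C14 homoenolate to the C8-acylated unsaturated spirolactone 13 (sets C9).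
4. Spirolactone 10 ⇐ Michael addition of formyl ketone 4 to methyl acrylate (quaternary C10), then reduction and lactonisation. Ring A ⇐ dienone 1 by rhodium-catalysed asymmetric vinylation (C5).
5. Ring order: A (from 1), lactone ring B (step 4), ring C (step 10), ring D (step 12).

Key step: step 12

Assumption: atom numbers follow ent-kaurane numbering of the target, and (R)-BINAP is taken to give (R)-3 by analogy with rhodium/BINAP additions to cyclohex-2-enone (the ligand antipode is used if the sense is reversed).

**Route**

Step 1
Reactants: 1 4,4-dimethylcyclohexa-2,5-dien-1-one; 2 potassium vinyltrifluoroborate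
Product: 3 (R)-5-ethenyl-4,4-dimethylcyclohex-2-en-1-one
Conditions: [Rh(cod)2]BF4 (3 mol %), (R)-BINAP (3.3 mol %), Et3N, toluene/H2O (10:1), 80 °C, 1.05 equiv of 2
Reagents that add atoms: none
Why: Rhodium-catalysed asymmetric 1,4-addition (Hayashi–Miyaura type) of the vinylborate desymmetrises the prochiral dienone, the BINAP–rhodium complex choosing one enantiotopic enone face and so setting C5, while limiting 2 to a slight excess should hold back a second addition to the product enone.

Step 2
Reactants: 3 (R)-5-ethenyl-4,4-dimethylcyclohex-2-en-1-one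
Product: 4 hydroxymethylene ketone
Conditions: NaH (1.5 equiv), HCO2Et (3 equiv), cat. EtOH, THF, 0 °C to rt; aq. HCl work-up
Reagents that add atoms: ethyl formate, CCOC=O
Why: Claisen-type α'-formylation takes place at the only enolisable position (C10) of the enone and gives the chelated hydroxymethylene ketone, which acidifies C10 for the next C–C bond.

Step 3
Reactants: 4 hydroxymethylene ketone; 5 methyl acrylate
Product: 6 formyl keto ester with quaternary C10
Conditions: Cs2CO3 (10 mol %), MeCN, 0 °C to rt
Reagents that add atoms: none
Why: Base-catalysed Michael addition of the soft 1,3-dicarbonyl carbanion to the acrylate creates quaternary C10, the acceptor approaching anti to the adjacent C5 vinyl group so that C9 ends up trans and the formyl carbon C20 cis to the C5 substituent.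

Step 4
Reactants: 6 formyl keto ester
Product: 8 vinyl spirolactone, via hydroxy ester 7 (not isolated)
Conditions: NaBH4 (0.3 equiv), THF/MeOH (10:1), −78 °C; then p-TsOH·H2O (5 mol %), toluene, 50 °C
Reagents that add atoms: none
Why: Chemoselective borohydride reduction of the aldehyde (faster at low temperature than the hindered conjugated ketone) followed by acid-catalysed 6-exo-trig lactonisation onto the methyl ester closes the δ-lactone without touching a stereocentre.

Step 5
Reactants: 8 vinyl spirolactone
Product: 10 dioxolane spirolactone, via aldehyde 9 (not isolated)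
Conditions: O3, CH2Cl2, −78 °C (Sudan red 7B end point); Me2S, −78 °C to rt; then HOCH2CH2OH, PPTS, benzene, reflux (Dean–Stark)
Reagents that add atoms: ethylene glycol, OCCO
Why: Ozonolysis cleaves the vinyl group faster than the electron-poor enone, and the C6 aldehyde is masked at once as its dioxolane by acid-catalysed acetalisation, which the hindered enone ketone resists, so the α-stereocentre C5 is not exposed for long.

Step 6
Reactants: 10 dioxolane spirolactone
Product: 11 lactone thioester
Conditions: LDA (2.2 equiv), THF, −78 °C; EtSC(O)Cl (1.1 equiv), −78 °C; aq. NH4Cl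
Reagents that add atoms: S-ethyl chlorothioformate, CCSC(Cl)=O
Why: Claisen-type C-acylation of the lithium lactone enolate installs C15 as a thioester that activates C8–C9 for the next steps and can later be reduced selectively; ring A has no enolisable hydrogen.

Step 7
Reactants: 11 lactone thioester
Product: 13 alkylidene lactone thioester, via selenide 12 (not isolated)
Conditions: PhSeCl (1.1 equiv), pyridine (1.2 equiv), CH2Cl2, 0 °C; then 30% aq. H2O2, 0 °C to rt
Reagents that add atoms: none
Why: α-Selenenylation of the 1,3-dicarbonyl and selenoxide syn-elimination towards the only β-hydrogens (at C9) give the doubly activated C8=C9 acceptor.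

Step 8
Reactants: 13 alkylidene lactone thioester; 14 2-(2-bromoethyl)-2-methyl-1,3-dioxolane
Product: 16 conjugate adduct, via Grignard reagent 15 (not isolated)
Conditions: 14, Mg turnings, THF, rt; then CuBr·SMe2 (10 mol %) and 13, THF, −78 °C; H2O quench
Reagents that add atoms: none
Why: Copper-catalysed conjugate addition of the Grignard reagent should go to the doubly activated alkylidene much faster than to the neopentyl-flanked ring A enone, and the nucleophile attacks C9 from the face of the flat C1 carbonyl, anti to the substituted C5, which sets C9 with C11 cis to C1.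

Step 9
Reactants: 16 conjugate adduct
Product: 17 methyl ketone
Conditions: oxalic acid (10 mol %), THF/H2O (4:1), rt
Reagents that add atoms: water, O
Why: Acid-catalysed hydrolysis cleaves the dialkyl ketal through its tertiary oxocarbenium ion far faster than the hindered aldehyde-derived dioxolane at C6, unmasking the C13 methyl ketone.

Step 10
Reactants: 17 methyl ketone
Product: 18 tricyclic keto thioester
Conditions: LDA (2.3 equiv), THF, −78 °C (inverse addition); then [Fe(DMF)3Cl2][FeCl4] (1.2 equiv), THF, −78 °C to rt, 0.01 M
Reagents that add atoms: none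
Why: Intramolecular oxidative heterocoupling of the dianion (stabilised C8 enolate plus kinetic methyl ketone enolate at C14) by the trivalent-iron oxidant forms the C8–C14 bond of the 1,4-dicarbonyl and closes ring C in a 6-exo mode; the tether delivers C14 perpendicular to the enolate plane on the face of C11, so the lactone and ring C become cis-fused and the thioester carbon C15 ends up cis to H-9.

Step 11
Reactants: 18 tricyclic keto thioester
Product: 19 keto aldehyde
Conditions: Et3SiH (3 equiv), 10% Pd/C (10 mol % Pd), acetone, rt
Reagents that add atoms: none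
Why: Fukuyama reduction (palladium-catalysed hydrosilane reduction of the thioester through an acyl–palladium intermediate) gives the C15 aldehyde and should leave lactone, ketones and acetal untouched.

Step 12
Reactants: 19 keto aldehyde; 20 1,1,1-tribromoethane
Product: 23 tetracyclic diol acetal, via bromovinyl chromium reagent 21 (not isolated), via bromoallylic alcohol 22 (not isolated)
Conditions: CrCl2 (10 equiv), 20 (2 equiv), THF/DMF (4:1), rt; then NiCl2 (10 mol %), 50 °C; H2O work-up
Reagents that add atoms: none
Why: Proposed new method: CrCl2 reduces CH3CBr3 to the (1-bromoethenyl)chromium carbenoid 21 (trivalent chromium), which adds only to the C15 aldehyde; the resulting 2-bromoallylic chromium alkoxide of 22 is then activated by catalytic NiCl2 (oxidative addition of zerovalent nickel to the C–Br bond, transmetalation to chromium) and adds to the C13 ketone, so that C16 with its methylene C17 is stitched between the two carbonyls in a formal (4+1) annulation. The closest known reaction types are the addition of chromium vinylidene carbenoids from 1,1,1-trihaloalkanes to aldehydes and the intramolecular Nozaki–Hiyama–Kishi addition of a vinyl bromide to a ketone. Ring D (C8–C14–C13–C16–C15) closes by 5-exo-trig attack of the C16–chromium bond on the C13 carbonyl. C15 is set in the first bond formation under non-chelating conditions (DMF-solvated chromium): the C15=O and lactone C7=O dipoles are opposed and the reagent passes the small C14 methylene instead of C9, which places the 15-OH on the side of H-9; C13 is set by the tether, because the two-carbon bridge can only span C8 and C13 on one face of ring C. The step needs chemoselectivity for the aldehyde over the C13 ketone, the C1 enone and the lactone, which the aldehyde preference of organochromium reagents secures, and it needs the ketone addition to outrun intermolecular coupling, which the five-membered ring size favours.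

Step 13
Reactants: 23 tetracyclic diol acetal
Product: 24 target CNP0521079.1
Conditions: 1 M aq. HCl/THF (1:4), 0 °C to rt
Reagents that add atoms: water, O
Why: Acid-catalysed hydrolysis of the dioxolane frees the C6 aldehyde; the bridgehead tertiary alcohol cannot ionise and dilute acid at room temperature should spare the secondary allylic alcohol.

**Compound list**

1 | 4,4-dimethylcyclohexa-2,5-dien-1-one | O=C1C=CC(C)(C)C=C1 | starting material
2 | potassium ethenyltrifluoroborate (potassium vinyltrifluoroborate) | [K+].C=C[B-](F)(F)F | starting material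
3 | (R)-5-ethenyl-4,4-dimethylcyclohex-2-en-1-one | O=C1C=CC(C)(C)[C@@H](C=C)C1 | intermediate
4 | (5R,6Z)-5-ethenyl-6-(hydroxymethylidene)-4,4-dimethylcyclohex-2-en-1-one | O=C1C=CC(C)(C)[C@@H](C=C)/C1=C/O | intermediate
5 | methyl acrylate | C=CC(=O)OC | starting material
6 | methyl 3-[(1S,6R)-6-ethenyl-1-formyl-5,5-dimethyl-2-oxocyclohex-3-en-1-yl]propanoate (propanoate chain trans to ethenyl) | COC(=O)CC[C@]1(C=O)C(=O)C=CC(C)(C)[C@H]1C=C | intermediate
7 | methyl 3-[6-ethenyl-1-(hydroxymethyl)-5,5-dimethyl-2-oxocyclohex-3-en-1-yl]propanoate (C5 and C10 as in 6) | COC(=O)CC[C@]1(CO)C(=O)C=CC(C)(C)[C@H]1C=C | intermediate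
8 | 11-ethenyl-10,10-dimethyl-2-oxaspiro[5.5]undec-8-ene-3,7-dione (lactone CH2O cis to ethenyl; C5 and C10 as in 24) | O=C1CC[C@]2(CO1)C(=O)C=CC(C)(C)[C@H]2C=C | intermediate
9 | 10,10-dimethyl-3,7-dioxo-2-oxaspiro[5.5]undec-8-ene-11-carbaldehyde (C5 and C10 as in 24) | O=C1CC[C@]2(CO1)C(=O)C=CC(C)(C)[C@H]2C=O | intermediate
10 | 11-(1,3-dioxolan-2-yl)-10,10-dimethyl-2-oxaspiro[5.5]undec-8-ene-3,7-dione (C5 and C10 as in 24) | O=C1CC[C@]2(CO1)C(=O)C=CC(C)(C)[C@H]2C3OCCO3 | intermediate
11 | S-ethyl 11-(1,3-dioxolan-2-yl)-10,10-dimethyl-3,7-dioxo-2-oxaspiro[5.5]undec-8-ene-4-carbothioate (C8 epimers and enol; C5 and C10 as in 24) | O=C1C(C(=O)SCC)C[C@]2(CO1)C(=O)C=CC(C)(C)[C@H]2C3OCCO3 | intermediate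
12 | S-ethyl 11-(1,3-dioxolan-2-yl)-10,10-dimethyl-3,7-dioxo-4-(phenylselanyl)-2-oxaspiro[5.5]undec-8-ene-4-carbothioate (C8 unassigned) | O=C1C([Se]c4ccccc4)(C(=O)SCC)C[C@]2(CO1)C(=O)C=CC(C)(C)[C@H]2C3OCCO3 | intermediate
13 | S-ethyl 11-(1,3-dioxolan-2-yl)-10,10-dimethyl-3,7-dioxo-2-oxaspiro[5.5]undeca-4,8-diene-4-carbothioate (C5 and C10 as in 24) | O=C1C(C(=O)SCC)=C[C@]2(CO1)C(=O)C=CC(C)(C)[C@H]2C3OCCO3 | intermediate
14 | 2-(2-bromoethyl)-2-methyl-1,3-dioxolane | CC1(CCBr)OCCO1 | starting material
15 | [2-(2-methyl-1,3-dioxolan-2-yl)ethyl]magnesium bromide | CC1(CC[Mg]Br)OCCO1 | intermediate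
16 | S-ethyl 11-(1,3-dioxolan-2-yl)-10,10-dimethyl-5-[2-(2-methyl-1,3-dioxolan-2-yl)ethyl]-3,7-dioxo-2-oxaspiro[5.5]undec-8-ene-4-carbothioate (C9 chain cis to C1; C8 epimers; C5, C9, C10 as in 24) | O=C1C(C(=O)SCC)[C@@H](CCC2(C)OCCO2)[C@]3(CO1)C(=O)C=CC(C)(C)[C@H]3C4OCCO4 | intermediate
17 | S-ethyl 11-(1,3-dioxolan-2-yl)-10,10-dimethyl-3,7-dioxo-5-(3-oxobutyl)-2-oxaspiro[5.5]undec-8-ene-4-carbothioate (C5, C9, C10 as in 24) | O=C1C(C(=O)SCC)[C@@H](CCC(C)=O)[C@]3(CO1)C(=O)C=CC(C)(C)[C@H]3C4OCCO4 | intermediate
18 | tricyclic keto thioester: rings A, B and C of 24 with C13 ketone, C8 bearing C(=O)SEt cis to H-9, lactone and ring C cis-fused, C6 as dioxolane (C5, C8, C9, C10 as in 24) | CCSC(=O)[C@]12CC(=O)CC[C@H]1[C@]3(COC2=O)C(=O)C=CC(C)(C)[C@H]3C4OCCO4 | intermediate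
19 | tricyclic keto aldehyde: as 18 with CHO (C15) on C8 | O=C[C@]12CC(=O)CC[C@H]1[C@]3(COC2=O)C(=O)C=CC(C)(C)[C@H]3C4OCCO4 | intermediate
20 | 1,1,1-tribromoethane | CC(Br)(Br)Br | starting material
21 | (1-bromoethenyl)chromium dichloride (trivalent chromium) | C=C(Br)[Cr](Cl)Cl | intermediate
22 | bromoallylic alcohol: as 19 with C8 bearing CH(OH)–C(Br)=CH2, C15 configured as in 24 | C=C(Br)[C@@H](O)[C@]12CC(=O)CC[C@H]1[C@]3(COC2=O)C(=O)C=CC(C)(C)[C@H]3C4OCCO4 | intermediate
23 | 6-(1,3-dioxolan-2-yl) acetal of the target (all six stereocentres as in 24) | C=C1[C@@H](O)[C@]23C[C@@]1(O)CC[C@H]2[C@]1(COC3=O)C(=O)C=CC(C)(C)[C@H]1C4OCCO4 | intermediate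
24 | CNP0521079.1: 13,15-dihydroxy-1-oxo-6,7-seco-kaura-2,16-dien-6-al 7,20-lactone with (5R,8S,9S,10S,13S,15R) configuration in ent-kaurane numbering | C=C1[C@@H](O)[C@]23C[C@@]1(O)CC[C@H]2[C@]1(COC3=O)C(=O)C=CC(C)(C)[C@H]1C=O | target

**Step count and risks**

Total step count: 13. Longest linear sequence: 13 steps (1 to 24).

Steps most likely to fail:

1. Step 12 (proposed new method). The bromovinyl chromium carbenoid may be lost by α-elimination or Takai-type olefination before it reaches the hindered aldehyde. Chelation-controlled addition may erode facial selectivity at C15, or the second-stage addition to the ketone may stall. Fallback: the two bond formations are run as separate, known operations starting from 19. 1-Bromo-1-lithioethene, generated from vinyl bromide and LDA in THF/Et2O/pentane at −110 °C, should add to the aldehyde in preference to the ketones and give the bromoallylic alcohol 22, which is isolated. An intramolecular Nozaki–Hiyama–Kishi reaction (CrCl2, 5 mol % NiCl2, DMSO, rt to 50 °C) should then close ring D and return to the route at 23. This detour creates no compound beyond those listed (F0).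

2. Step 10. Intermolecular oxidative dimerisation, incomplete regiocontrol in the second deprotonation or attack of the base on the thioester may outcompete the ring closure. Fallback: ring C is closed by a radical addition instead of a dianion coupling, setting out from 13. Copper-catalysed conjugate addition of (3-chlorobut-3-en-1-yl)magnesium bromide (CuBr·SMe2, THF, −78 °C) should give the chlorobutenyl lactone thioester F1. Oxidative free-radical cyclisation with Mn(OAc)3·2H2O and Cu(OAc)2 in AcOH at 50 °C (6-endo attack of the C8 radical on the CH2 terminus, oxidation of the α-chloro radical, hydrolysis to the ketone) should return to the route at 18 with the same cis ring fusion.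

3. Step 8. The organometallic may add to the ring A enone, the C1 ketone or the thioester, or attack C9 with poor facial selectivity. Fallback: a tin-hydride Giese reaction replaces the organocopper addition, starting from 13 and bromide 14. With Bu3SnH (syringe pump) and catalytic AIBN in benzene at 80 °C, the nucleophilic primary alkyl radical from 14 should add only to the doubly activated C8=C9 bond, from the same C1 face. Hydrogen transfer to C8 returns to the route at 16. This detour creates no compound beyond those listed (F0).

**Further compounds**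

F0 | step 12 | none | none
F1 | step 10 | S-ethyl 5-(3-chlorobut-3-en-1-yl)-11-(1,3-dioxolan-2-yl)-10,10-dimethyl-3,7-dioxo-2-oxaspiro[5.5]undec-8-ene-4-carbothioate (C5, C9, C10 as in 24) | O=C1C(C(=O)SCC)[C@@H](CCC(Cl)=C)[C@]3(CO1)C(=O)C=CC(C)(C)[C@H]3C4OCCO4
F0 | step 8 | none | none
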